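## The problem

Compound 19 is a flavone: benzo ring A is fused to pyranone ring C along C4a–C8a, and aryl ring B is attached at C2. Ring A carries oxygen on four of its six carbons (methoxy at C5 and C8, prenyloxy at C7, the ring oxygen O1 at C8a), so the first task is to place differentiated oxygen substituents on one benzene ring without ambiguity. The target has no stereocentre. C2 and C3 are stereogenic only in saturated precursors of ring C, where C2 (set first) can direct C3, but both become sp2 when the C2=C3 bond appears, so no stereocontrol is needed. The fragile group is the aryl prenyl ether, which does not survive strong Brønsted or Lewis acids, hydrogenolysis, electrophilic oxidants that attack trisubstituted alkenes, or prolonged heating. The hydroxyl groups on C3 and C4' must be told apart, because the first ends methylated and the second free. The C4' oxygen therefore needs a protecting group whose removal spares the prenyl ether, which excludes acetals (acid) and benzyl ethers (hydrogenolysis) for the last step. The enabling feature is the pair C3/C4 of ring C: two adjacent oxygen-bearing carbons, an enol ether beside a carbonyl, which is the oxidation pattern of a dehydrogenated acyloin. The C3–C4 bond can therefore be traced to two formyl groups held in a 1,6-relationship by C4a, C8a, O1 and C2.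

## Retrosynthesis

**19 from 18 (O–S bond at C4').** The free phenol is released last from benzenesulfonate 18. A sulfonate is preferred to an acetal or a benzyl ether because it falls to aqueous alkali, to which the prenyl ether is inert. It also survives every earlier operation (carbonate bases, hydride, radical bromination, periodinane oxidation) and deactivates ring B in the bromination. The forward step must cleave at sulfur faster than base opens the pyranone.

**18 from 17, and 17 from 15 (C3–O–CH3, then the C2–C3 oxidation level).** The C3 methoxy group comes from flavonol 17, whose only other acidic oxygen is masked. Flavonol 17 is the enol of dione 16, which is the oxidation product of ketol 15. Any regio- or stereoisomer of the ketol gives the same dione, so the oxidation removes all isomer questions raised by the ring closure.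

**15 from 14 (C3–C4, the key cut).** Opening ring C between the hydroxyl-bearing carbon and the carbonyl carbon gives dialdehyde 14, in which each of the two carbons is a formyl group. The neighbouring cuts are less suitable:
- A C4–C4a cut would require acid-mediated acylation of ring A with the prenyl ether present.
- An O1–C2 or C2–C3 cut would require an aryl methyl ketone and a dehydrative or oxidative cyclisation, which is least reliable when C5 bears a methoxy group.

The C3–C4 cut needs only a nucleophilic carbene catalyst and a weak base. Precursor 14 has no ring C and one stereocentre, present as the racemate. The forward reaction must favour six-membered ring closure over intermolecular coupling and over loss of the aryloxy tether.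

**14 from 13 and 12, then 12 from 8 and 11 (O1–C2).** The two formyl groups are unveiled together from diol 13, which comes from aldehyde ester 12 by hydride reduction. This redox detour is accepted because an ester is the one robust, highly SN2-active form of the two-carbon unit. Cutting the aryl ether bond O1–C2 of 12 gives salicylaldehyde 8 (all of ring A) and α-bromo ester 11 (ring B, C2 and C3), two fragments of similar size. The forward step is a Williamson reaction at a carbon that has no β-hydrogen.

**11 from 10 and 9 (C–Br, O–S).** The bromide is introduced at the benzylic, α-ester position of sulfonate 10, which is made from commercial methyl homovanillate 9.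

**8 from 6 and 7, 6 from 4, 4 from 2, 2 from 1 (O-prenyl, C–CHO, two C–O bonds, O–CH3).** Prenyl bromide 7 is attached to the C4 hydroxyl of dihydroxy aldehyde 6. The other hydroxyl is hydrogen-bonded to the formyl group, so the two are differentiated without protection. This is why formylation (through iminium salt 5) precedes prenylation: mono-prenylation of symmetric diol 4 would be statistical. Diol 4 is C2-symmetric, so its formylation has only one possible outcome. It is derived from dibromide 2 by exchanging both bromides for hydroxyl (through bromophenol 3), and 2 is the methyl ether of commercial 1. In 1 the para-methoxy group and the two ortho bromides already mark all four oxygen positions of ring A.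

## Roads not taken

**Alternative 1:** Ring A is cut at C8–C8a and C4a–C5, leaving pyranone sulfone A2, which already holds ring B and the C3 methoxy group. In the forward key step the 4-methoxy bis(silyloxy)diene A3 adds across C5=C6 of A2. Loss of the sulfinate and of one methoxy group as the alcohol then aromatises ring A and gives 5,7-dihydroxyflavone A1.
- Merits: ring C arrives at the final oxidation level with C3 already methylated, and the C8 methoxy group is placed by the diene with no aromatic substitution chemistry.
- Weak points: A2 needs its own multistep preparation from a furan. Cycloaddition onto the C5=C6 bond of a 4-pyranone with aromatisation by double elimination is not an established reaction. A1 still needs selective 7-O-prenylation with 7, forcing methylation of the chelated C5 hydroxyl, and acidic removal of an acetal protecting group beside the new prenyl ether.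
- Comparison: both routes rest on one unprecedented step. Alternative 1 is better in that it needs no redox manipulation of ring C. The chosen plan has against this simple, well-known chemistry on either side of its key step and no acid after step 4.

**Alternative 2:** Ring A is cut at C4a–C8a and C5–C6 and built by benzannulation. Thermal opening of cyclobutenone A5 gives a vinylketene that adds methoxyethyne A6, and the electrocyclic cascade gives phenol A4, whose only free hydroxyl is the future O1.
- Merits: complete regiocontrol over four different oxygen substituents, and a phenol ready for ortho-formylation.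
- Weak points: A5 and A6 are not commodity chemicals and A6 is volatile and unstable. A4 carries benzyl where prenyl is needed, so a hydrogenolysis and a prenylation must be inserted before the alkene is present. The step builds only ring A, so ring C must still be made by another method (for instance the present one).
- Comparison: Alternative 2 would be preferable only if the hydroxyl groups of a symmetric precursor could not be differentiated. In the chosen plan the symmetry of 4 and the hydrogen bond in 6 solve that problem in two conventional steps and give 8 with the prenyl group already in place.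

**Alternative 3:** Ring C is cut at C4–C4a. The (E)-3-aryloxy-2-methoxyacrylic acid A8 is activated as a mixed anhydride under strongly acidic conditions, and its acylium carbon attacks the only free position ortho to the ether oxygen of ring A, closing ring C to flavone A7.
- Merits: cycliacylation of 3-aryloxyacrylic acids to chromones is an established reaction type. The attacked position is activated by three oxygen substituents. A7 has the C3 methoxy group and the full oxidation level.
- Weak points: A8 is a tetrasubstituted enol ether whose E geometry must be secured or equilibrated. The acylium conditions exclude a prenyl ether, so A7 carries benzyl at C7 and needs debenzylation, prenylation with 7 and desulfonylation afterwards.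
- Comparison: the ring closure of Alternative 3 is more secure than that of the chosen plan. The chosen plan has against this a base-only sequence in which the prenyl ether is installed once and never exchanged, precursors with no alkene geometry to control, and a key step whose regio- and stereochemical outcome is irrelevant because all ketol isomers converge on 17.

Key step: step 10

Assumption: every intermediate with a stereocentre (11–16) is handled as the racemate and 15 is drawn as one enantiomer of the trans pair; compounds 1 and 9 are taken as catalogue chemicals.

## Route

Step 1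
Reactants: 1 2,6-dibromo-4-methoxyphenol
Product: 2 1,3-dibromo-2,5-dimethoxybenzene
Conditions: MeI, K2CO3, acetone, reflux
Reagents that add atoms: iodomethane, CI
Why: Williamson O-methylation of an acidic phenol; it fixes the future C8 methoxy group and leaves two equivalent bromides as handles for the flanking oxygens.

Step 2
Reactants: 2 1,3-dibromo-2,5-dimethoxybenzene
Product: 4 2,5-dimethoxybenzene-1,3-diol, via 3-bromo-2,5-dimethoxyphenol 3 (not isolated)
Conditions: Pd2(dba)3 (2 mol%), tBuXPhos (8 mol%), KOH (6 equiv), 1,4-dioxane/H2O (1:1), 100 °C, Ar; then aq. HCl
Reagents that add atoms: potassium hydroxide, [K+].[OH-]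
Why: Palladium-catalysed hydroxylation of aryl bromides with hydroxide (oxidative addition to zerovalent palladium, bromide–hydroxide exchange, C–O reductive elimination from the bulky biarylphosphine complex) is applied twice to a C2-symmetric dibromide, so no site selectivity is needed; the second coupling runs on the bromophenoxide of 3.

Step 3
Reactants: 4 2,5-dimethoxybenzene-1,3-diol
Product: 6 2,4-dihydroxy-3,6-dimethoxybenzaldehyde, via iminium chloride 5 (not isolated)
Conditions: POCl3 (1.2 equiv), DMF (3 equiv), MeCN, 0 °C → rt; then H2O, 50 °C
Reagents that add atoms: N,N-dimethylformamide, CN(C)C=O; water, O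
Why: Vilsmeier–Haack formylation; the two free ring positions of 4 are equivalent and each is ortho or para to both hydroxyl groups, and the iminium group of 5 deactivates the ring against a second attack before hydrolysis releases the aldehyde.

Step 4
Reactants: 6 2,4-dihydroxy-3,6-dimethoxybenzaldehyde; 7 prenyl bromide (1-bromo-3-methylbut-2-ene)
Product: 8 2-hydroxy-3,6-dimethoxy-4-(prenyloxy)benzaldehyde
Conditions: K2CO3 (1.1 equiv), acetone, rt → 40 °C
Reagents that add atoms: none
Why: Regioselective Williamson etherification; the C2 hydroxyl is held in a hydrogen bond to the formyl group, so one equivalent of mild base ionises and alkylates the C4 hydroxyl, as is general for 2,4-dihydroxybenzaldehydes.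

Step 5
Reactants: 9 methyl homovanillate (methyl (4-hydroxy-3-methoxyphenyl)acetate)
Product: 10 methyl [4-(benzenesulfonyloxy)-3-methoxyphenyl]acetate
Conditions: PhSO2Cl, NEt3, DMAP (cat.), CH2Cl2, 0 °C → rt
Reagents that add atoms: benzenesulfonyl chloride, O=S(=O)(Cl)c1ccccc1
Why: Sulfonylation of the phenol; the benzenesulfonate resists carbonate bases, hydride, radical bromination and oxidants, lowers the electron density of ring B, and is removable at the end with aqueous alkali, which the prenyl ether tolerates.

Step 6
Reactants: 10 methyl [4-(benzenesulfonyloxy)-3-methoxyphenyl]acetate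
Product: 11 rac-methyl bromo[4-(benzenesulfonyloxy)-3-methoxyphenyl]acetate
Conditions: NBS (1.05 equiv), AIBN (5 mol%), PhCF3, 85 °C
Reagents that add atoms: N-bromosuccinimide, O=C1CCC(=O)N1Br
Why: Wohl–Ziegler radical bromination at the doubly activated benzylic, α-ester position; the sulfonate-deactivated ring and the non-polar medium disfavour electrophilic ring bromination, and the sulfonyl group has no benzylic hydrogen of its own.

Step 7
Reactants: 8 2-hydroxy-3,6-dimethoxy-4-(prenyloxy)benzaldehyde; 11 rac-methyl bromo[4-(benzenesulfonyloxy)-3-methoxyphenyl]acetate
Product: 12 rac-methyl [4-(benzenesulfonyloxy)-3-methoxyphenyl][2-formyl-3,6-dimethoxy-5-(prenyloxy)phenoxy]acetate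
Conditions: K2CO3, DMF, rt
Reagents that add atoms: none
Why: Williamson ether synthesis by SN2 displacement of an α-bromo ester with the phenoxide of 8 forms the O1–C2 bond; the bromide has no β-hydrogen, so elimination cannot compete. C2 is formed as a racemate, which is acceptable because it becomes sp2 in step 11.

Step 8
Reactants: 12 rac-methyl [4-(benzenesulfonyloxy)-3-methoxyphenyl][2-formyl-3,6-dimethoxy-5-(prenyloxy)phenoxy]acetate
Product: 13 rac-4-{2-hydroxy-1-[2-(hydroxymethyl)-3,6-dimethoxy-5-(prenyloxy)phenoxy]ethyl}-2-methoxyphenyl benzenesulfonate
Conditions: LiBH4, THF, 0 °C → rt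
Reagents that add atoms: none
Why: LiBH4 reduces both the formyl group and the activated α-aryloxy ester to primary alcohols and leaves the aryl sulfonate and the alkene alone; going through the diol avoids a partial reduction of an ester beside a more reactive aldehyde.

Step 9
Reactants: 13 rac-4-{2-hydroxy-1-[2-(hydroxymethyl)-3,6-dimethoxy-5-(prenyloxy)phenoxy]ethyl}-2-methoxyphenyl benzenesulfonate
Product: 14 rac-4-{1-[2-formyl-3,6-dimethoxy-5-(prenyloxy)phenoxy]-2-oxoethyl}-2-methoxyphenyl benzenesulfonate
Conditions: Dess–Martin periodinane (2.6 equiv), NaHCO3, CH2Cl2, 0 °C → rt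
Reagents that add atoms: none
Why: Dess–Martin oxidation converts the electron-rich benzylic alcohol and the β-aryloxy primary alcohol to aldehydes under buffered, base-free conditions that neither enolise the new α-aryl aldehyde nor touch the prenyl ether; excess oxidant added at once keeps a hydroxy aldehyde, and hence a lactol, from accumulating. The dialdehyde is passed through a short silica pad and used at once.

Step 10
Reactants: 14 rac-4-{1-[2-formyl-3,6-dimethoxy-5-(prenyloxy)phenoxy]-2-oxoethyl}-2-methoxyphenyl benzenesulfonate
Product: 15 rac-4-[(2R,3R)-3-hydroxy-5,8-dimethoxy-4-oxo-7-(prenyloxy)chroman-2-yl]-2-methoxyphenyl benzenesulfonate (trans)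
Conditions: 3-benzyl-5-(2-hydroxyethyl)-4-methylthiazolium chloride (20 mol%), NEt3 (1 equiv), EtOH (0.02 M), 60 °C, Ar
Reagents that add atoms: none
Why: Proposed new method: the carbene released from the thiazolium salt by NEt3 adds to a formyl group of 14, proton transfer gives the Breslow intermediate (an acyl-anion equivalent), and this attacks the second formyl carbon to form C3–C4 before the carbene is expelled. The closest known reaction type is the carbene-catalysed intramolecular crossed benzoin of 2-(2-oxoalkoxy)benzaldehydes (aldehyde–ketone), which gives 3-hydroxychroman-4-ones; an aldehyde–aldehyde version on an α-aryloxy aldehyde has not been shown. Ring C closes in the 6-exo-trig mode across a short, rigid tether made of the ortho-disubstituted arene, O1 and the single sp3 carbon C2. If the ring A formyl group is the donor, the aryl ketone 15 forms directly; if the aliphatic formyl group is the donor, carbonyl and hydroxyl are first placed the other way round, and NEt3 is expected to move that isomer through the common enediol to 15, in which the carbonyl is conjugated with the trialkoxyarene. The new stereocentre C3 is set relative to C2 under thermodynamic control, since benzoin addition and enolisation are reversible and trans-15 carries the aryl and hydroxyl groups both equatorial. No regio- or stereoselectivity is required, because every ketol isomer is oxidised to the same dione in step 11. What is required is chemoselectivity for ring closure over intermolecular benzoin and over loss of the ring A aryloxide from a Breslow intermediate at C3; high dilution, the tether, a weak amine base and an alcohol solvent that holds the α-aryloxy aldehyde largely as its hemiacetal are chosen to secure it.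

Step 11
Reactants: 15 rac-4-[(2R,3R)-3-hydroxy-5,8-dimethoxy-4-oxo-7-(prenyloxy)chroman-2-yl]-2-methoxyphenyl benzenesulfonate
Product: 17 4-[3-hydroxy-5,8-dimethoxy-4-oxo-7-(prenyloxy)-4H-chromen-2-yl]-2-methoxyphenyl benzenesulfonate, via chromane-3,4-dione 16 (not isolated)
Conditions: Dess–Martin periodinane (1.2 equiv), NaHCO3, CH2Cl2, 0 °C → rt
Reagents that add atoms: none
Why: Dess–Martin oxidation of an α-hydroxy ketone to the 1,2-dione; dione 16 has an acidic C2–H and tautomerises to the 3-hydroxychromone 17, which removes both stereocentres. Any regio- or stereoisomeric ketol carried over from step 10 gives the same dione.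

Step 12
Reactants: 17 4-[3-hydroxy-5,8-dimethoxy-4-oxo-7-(prenyloxy)-4H-chromen-2-yl]-2-methoxyphenyl benzenesulfonate
Product: 18 2-methoxy-4-[3,5,8-trimethoxy-4-oxo-7-(prenyloxy)-4H-chromen-2-yl]phenyl benzenesulfonate
Conditions: MeI, K2CO3, acetone, reflux
Reagents that add atoms: iodomethane, CI
Why: Williamson O-methylation of the enolic C3 hydroxyl of a flavonol, a standard reaction; the only other acidic oxygen, at C4', is masked as the sulfonate.

Step 13
Reactants: 18 2-methoxy-4-[3,5,8-trimethoxy-4-oxo-7-(prenyloxy)-4H-chromen-2-yl]phenyl benzenesulfonate
Product: 19 4'-hydroxy-3,5,8,3'-tetramethoxy-7-prenyloxyflavone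
Conditions: KOH (2 M aq.), 1,4-dioxane, 60 °C; then aq. HCl to pH 5
Reagents that add atoms: none
Why: Hydrolysis of an aryl sulfonate by attack of hydroxide at sulfur; the C4' oxide, conjugated with the pyranone carbonyl, is a good leaving group and once formed it deactivates C2 toward base. An alcohol-free medium avoids an alkyl sulfonate that could re-alkylate the phenoxide, and the prenyl ether is inert to alkali.

## Compound list

1 | 2,6-dibromo-4-methoxyphenol | COc1cc(Br)c(O)c(Br)c1 | starting material
2 | 1,3-dibromo-2,5-dimethoxybenzene | COc1cc(Br)c(OC)c(Br)c1 | intermediate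
3 | 3-bromo-2,5-dimethoxyphenol (formed in the flask, not isolated) | COc1cc(O)c(OC)c(Br)c1 | intermediate
4 | 2,5-dimethoxybenzene-1,3-diol | COc1cc(O)c(OC)c(O)c1 | intermediate
5 | (2,4-dihydroxy-3,6-dimethoxybenzylidene)dimethylammonium chloride (formed in the flask, not isolated) | COc1cc(O)c(OC)c(O)c1C=[N+](C)C.[Cl-] | intermediate
6 | 2,4-dihydroxy-3,6-dimethoxybenzaldehyde | COc1cc(O)c(OC)c(O)c1C=O | intermediate
7 | prenyl bromide (1-bromo-3-methylbut-2-ene) | CC(C)=CCBr | starting material
8 | 2-hydroxy-3,6-dimethoxy-4-(prenyloxy)benzaldehyde (prenyl = 3-methylbut-2-en-1-yl) | COc1cc(OCC=C(C)C)c(OC)c(O)c1C=O | intermediate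
9 | methyl homovanillate, methyl (4-hydroxy-3-methoxyphenyl)acetate | COC(=O)Cc1ccc(O)c(OC)c1 | starting material
10 | methyl [4-(benzenesulfonyloxy)-3-methoxyphenyl]acetate | COC(=O)Cc1ccc(OS(=O)(=O)c2ccccc2)c(OC)c1 | intermediate
11 | rac-methyl bromo[4-(benzenesulfonyloxy)-3-methoxyphenyl]acetate (racemate) | COC(=O)C(Br)c1ccc(OS(=O)(=O)c2ccccc2)c(OC)c1 | intermediate
12 | rac-methyl [4-(benzenesulfonyloxy)-3-methoxyphenyl][2-formyl-3,6-dimethoxy-5-(prenyloxy)phenoxy]acetate (racemate) | COC(=O)C(Oc1c(C=O)c(OC)cc(OCC=C(C)C)c1OC)c1ccc(OS(=O)(=O)c2ccccc2)c(OC)c1 | intermediate
13 | rac-4-{2-hydroxy-1-[2-(hydroxymethyl)-3,6-dimethoxy-5-(prenyloxy)phenoxy]ethyl}-2-methoxyphenyl benzenesulfonate (racemate) | OCC(Oc1c(CO)c(OC)cc(OCC=C(C)C)c1OC)c1ccc(OS(=O)(=O)c2ccccc2)c(OC)c1 | intermediate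
14 | rac-4-{1-[2-formyl-3,6-dimethoxy-5-(prenyloxy)phenoxy]-2-oxoethyl}-2-methoxyphenyl benzenesulfonate (racemate) | O=CC(Oc1c(C=O)c(OC)cc(OCC=C(C)C)c1OC)c1ccc(OS(=O)(=O)c2ccccc2)c(OC)c1 | intermediate
15 | rac-4-[(2R,3R)-3-hydroxy-5,8-dimethoxy-4-oxo-7-(prenyloxy)chroman-2-yl]-2-methoxyphenyl benzenesulfonate (trans, racemate, one enantiomer drawn) | COc1cc(OCC=C(C)C)c(OC)c2O[C@H](c3ccc(OS(=O)(=O)c4ccccc4)c(OC)c3)[C@@H](O)C(=O)c12 | intermediate
16 | rac-4-[5,8-dimethoxy-3,4-dioxo-7-(prenyloxy)chroman-2-yl]-2-methoxyphenyl benzenesulfonate (formed in the flask, not isolated) | COc1cc(OCC=C(C)C)c(OC)c2OC(c3ccc(OS(=O)(=O)c4ccccc4)c(OC)c3)C(=O)C(=O)c12 | intermediate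
17 | 4-[3-hydroxy-5,8-dimethoxy-4-oxo-7-(prenyloxy)-4H-chromen-2-yl]-2-methoxyphenyl benzenesulfonate | COc1cc(OCC=C(C)C)c(OC)c2oc(-c3ccc(OS(=O)(=O)c4ccccc4)c(OC)c3)c(O)c(=O)c12 | intermediate
18 | 2-methoxy-4-[3,5,8-trimethoxy-4-oxo-7-(prenyloxy)-4H-chromen-2-yl]phenyl benzenesulfonate | COc1cc(OCC=C(C)C)c(OC)c2oc(-c3ccc(OS(=O)(=O)c4ccccc4)c(OC)c3)c(OC)c(=O)c12 | intermediate
19 | 4'-hydroxy-3,5,8,3'-tetramethoxy-7-prenyloxyflavone, 2-(4-hydroxy-3-methoxyphenyl)-3,5,8-trimethoxy-7-(prenyloxy)-4H-chromen-4-one (no stereocentre) | COc1cc(-c2oc3c(OC)c(OCC=C(C)C)cc(OC)c3c(=O)c2OC)ccc1O | target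

## Step count and least certain steps

Total step count: 13. Longest linear sequence: 11 steps (steps 1–4 and 7–13, from 1). The ring B branch (steps 5 and 6) joins at step 7.

**Step 10 (key step).** The most likely failure is fragmentation in place of ring closure. If the Breslow intermediate forms at the aliphatic formyl group, the ring A aryloxide is β to the acyl-anion carbon and can be expelled, a known carbene-catalysed redox pathway of α-aryloxy aldehydes. The ortho-formyl group makes that aryloxide a good leaving group, and the same formyl group, flanked by two oxygen substituents, is a hindered and electron-rich acceptor, so cyclisation may not outrun loss of the tether. A reversible 5-exo aldol closure from the enol of the aliphatic aldehyde may also hold material back.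

Fallback (known chemistry): from 14, pinacol cyclisation with SmI2 (THF, t-BuOH, −78 °C) joins the two formyl carbons by ketyl coupling, as is established for α-oxygenated dialdehydes. It should give 4-[3,4-dihydroxy-5,8-dimethoxy-7-(prenyloxy)chroman-2-yl]-2-methoxyphenyl benzenesulfonate F1 as a mixture of racemic diastereomers. Swern oxidation of both hydroxyl groups of F1 ((COCl)2, DMSO, CH2Cl2, −78 °C; NEt3) gives dione 16, which tautomerises to 17, where the route is rejoined.

**Step 2.** The most likely failure is incomplete exchange of the second bromide, or diaryl ether formation. After the first coupling the substrate is an electron-rich bromophenoxide that adds to palladium more slowly and also competes with hydroxide as the oxygen nucleophile.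

Fallback: from 2, double Miyaura borylation (B2pin2, PdCl2(dppf), KOAc, 1,4-dioxane, 90 °C) gives 2,2'-(2,5-dimethoxy-1,3-phenylene)bis(4,4,5,5-tetramethyl-1,3,2-dioxaborolane) F2. Oxidation of both C–B bonds (H2O2, NaOH, THF, 0 °C) returns to 4.

**Step 7.** The most likely failure is slow alkylation of the doubly flanked, hydrogen-bonded phenoxide. Under prolonged basic treatment this would be followed by aldol closure of the product's ester enolate onto the neighbouring formyl group. Ring bromination in step 6 would hurt the same junction.

Fallback: from 10, hydroxylation of the lithium enolate (LiHMDS, THF, −78 °C; 2-(benzenesulfonyl)-3-phenyloxaziridine) gives rac-methyl [4-(benzenesulfonyloxy)-3-methoxyphenyl](hydroxy)acetate F3. Mitsunobu etherification of F3 with 8 (PPh3, DIAD, THF, 0 °C → rt) forms the same ether under neutral conditions and returns to 12. This detour bypasses step 6 as well.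

**Step 9.** The most likely failure is lactol formation after the first oxidation, with over-oxidation to a seven-membered lactone. This happens if the aliphatic alcohol is oxidised before the benzylic one. Enolisation and aldol loss of the dialdehyde on handling is the second concern.

Fallback: from 13, MnO2 (CH2Cl2, rt) oxidises only the benzylic alcohol and gives rac-4-{1-[2-formyl-3,6-dimethoxy-5-(prenyloxy)phenoxy]-2-hydroxyethyl}-2-methoxyphenyl benzenesulfonate F4, a stable compound that can be purified and stored. A single Dess–Martin oxidation of F4 immediately before step 10 returns to 14.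

## Further compounds

F1 | step 10 | 4-[3,4-dihydroxy-5,8-dimethoxy-7-(prenyloxy)chroman-2-yl]-2-methoxyphenyl benzenesulfonate (mixture of racemic diastereomers, configuration not controlled) | COc1cc(OCC=C(C)C)c(OC)c2OC(c3ccc(OS(=O)(=O)c4ccccc4)c(OC)c3)C(O)C(O)c12
F2 | step 2 | 2,2'-(2,5-dimethoxy-1,3-phenylene)bis(4,4,5,5-tetramethyl-1,3,2-dioxaborolane) | COc1cc(B2OC(C)(C)C(C)(C)O2)c(OC)c(B2OC(C)(C)C(C)(C)O2)c1
F3 | step 7 | rac-methyl [4-(benzenesulfonyloxy)-3-methoxyphenyl](hydroxy)acetate (racemate) | COC(=O)C(O)c1ccc(OS(=O)(=O)c2ccccc2)c(OC)c1
F4 | step 9 | rac-4-{1-[2-formyl-3,6-dimethoxy-5-(prenyloxy)phenoxy]-2-hydroxyethyl}-2-methoxyphenyl benzenesulfonate (racemate) | OCC(Oc1c(C=O)c(OC)cc(OCC=C(C)C)c1OC)c1ccc(OS(=O)(=O)c2ccccc2)c(OC)c1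
A1 | alternative 1 | 5,7-dihydroxy-3,8-dimethoxy-2-[3-methoxy-4-(methoxymethoxy)phenyl]-4H-chromen-4-one | COCOc1ccc(-c2oc3c(OC)c(O)cc(O)c3c(=O)c2OC)cc1OC
A2 | alternative 1 | 3-methoxy-2-[3-methoxy-4-(methoxymethoxy)phenyl]-5-(phenylsulfonyl)-4H-pyran-4-one | COCOc1ccc(-c2occ(S(=O)(=O)c3ccccc3)c(=O)c2OC)cc1OC
A3 | alternative 1 | 1,4-dimethoxy-1,3-bis(trimethylsilyloxy)buta-1,3-diene (alkene geometry not specified) | COC=C(O[Si](C)(C)C)C=C(OC)O[Si](C)(C)C
A4 | alternative 2 | 3-(benzyloxy)-2,5-dimethoxyphenol | COc1cc(O)c(OC)c(OCc2ccccc2)c1
A5 | alternative 2 | 3-(benzyloxy)-4-methoxycyclobut-2-en-1-one (racemate) | COC1C(OCc2ccccc2)=CC1=O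
A6 | alternative 2 | methoxyethyne | COC#C
A7 | alternative 3 | 7-(benzyloxy)-3,5,8-trimethoxy-2-[3-methoxy-4-(tosyloxy)phenyl]-4H-chromen-4-one | COc1cc(-c2oc3c(OC)c(OCc4ccccc4)cc(OC)c3c(=O)c2OC)ccc1OS(=O)(=O)c1ccc(C)cc1
A8 | alternative 3 | (E)-3-[3-(benzyloxy)-2,5-dimethoxyphenoxy]-2-methoxy-3-[3-methoxy-4-(tosyloxy)phenyl]prop-2-enoic acid | COc1cc(OCc2ccccc2)c(OC)c(O/C(c2ccc(OS(=O)(=O)c3ccc(C)cc3)c(OC)c2)=C(/OC)C(=O)O)c1
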